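A direct plan would esterify the secondary hydroxyl of the O-silylated tert-butyl (R)-aryllactate A1 with bis-silylated caffeic acid A2 (carbodiimide, DMAP) and would then strip the protected depside A3 of three silyl ethers and the tert-butyl ester. Its weakest steps would be:
- the making of enantiopure A1 (asymmetric dihydroxylation of a ferulate, then selective removal of the benzylic hydroxyl), which would be longer than the rest of the plan;
- the esterification, a slow acylation of a hindered α-hydroxy ester in which the basic catalyst could erode the neighbouring stereocentre;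
- the final deprotection, in which fluoride would set free phenoxides beside the labile depside ester.

The route would rest on the bond between C3 of the lactate unit and C1 of the 4-hydroxy-3-methoxyphenyl ring. C2 of the target carries an ester oxygen and a carboxyl group, so the three-carbon unit is a masked pyruvate enol: its achiral 2-(caffeoyloxy)acrylate would already hold the complete depside ester. Rhodium-catalysed conjugate addition of the arylboronic acid would attach the guaiacyl ring, and ligand-controlled protonation of the resulting enolate would set C2 in the same operation. No chiral aryllactate would have to be made, no hindered alcohol would be acylated beside a stereocentre, and only one acetonide and one tert-butyl ester would remain to be removed by a single acidolysis.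

Key step: step 3

Remark: C2 of the target is (R) (CIP order O > CO2H > CH2Ar > H); compounds 1, 2, 4 and 7 are taken as catalogue chemicals.

Step 1
Reactants: 1 5-bromo-2,2-dimethyl-1,3-benzodioxole; 2 acrylic acid (1.3 equiv)
Product: 3 (2E)-3-(2,2-dimethyl-1,3-benzodioxol-5-yl)prop-2-enoic acid
Conditions: Pd(OAc)2 (2 mol%), P(o-tol)3 (4 mol%), Et3N (3 equiv), MeCN, 90 °C; then cold 1 M citric acid
Reagents that add atoms: none
Why: Mizoroki–Heck reaction: oxidative addition of the aryl bromide to zerovalent palladium (formed in situ from Pd(OAc)2 and the phosphine), syn-insertion of the acrylate and syn-β-hydride elimination should give the (E)-cinnamic acid; the catechol acetonide is inert to amine base and no stereocentre is formed.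

Step 2
Reactants: 3 (2E)-3-(2,2-dimethyl-1,3-benzodioxol-5-yl)prop-2-enoic acid; 4 tert-butyl pyruvate (tert-butyl 2-oxopropanoate, 1.3 equiv)
Product: 6 tert-butyl 2-{[(2E)-3-(2,2-dimethyl-1,3-benzodioxol-5-yl)prop-2-enoyl]oxy}prop-2-enoate, via acid chloride 5 (not isolated)
Conditions: (COCl)2 (1.2 equiv), DMF (cat.), CH2Cl2, 0 °C to rt, then evaporation; 4 (added slowly), Et3N (1.5 equiv), DMAP (5 mol%), BHT (trace), CH2Cl2, −20 °C to rt
Reagents that add atoms: none
Why: Acid chloride formation through the chloroiminium salt from DMF and oxalyl chloride, then O-acylation of the amine-generated enolate of the α-keto ester, the known preparation of captodative 2-acyloxyacrylates from pyruvates and acyl chlorides; the hard acyl electrophile reacts at the enolate oxygen, the cinnamoyl chloride has no α-hydrogen and so cannot form a ketene, slow addition of 4 keeps its aldol self-condensation down, and no stereocentre is formed.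

Step 3
Reactants: 6 tert-butyl 2-{[(2E)-3-(2,2-dimethyl-1,3-benzodioxol-5-yl)prop-2-enoyl]oxy}prop-2-enoate; 7 (4-hydroxy-3-methoxyphenyl)boronic acid (1.5 equiv)
Product: 8 tert-butyl (2R)-2-{[(2E)-3-(2,2-dimethyl-1,3-benzodioxol-5-yl)prop-2-enoyl]oxy}-3-(4-hydroxy-3-methoxyphenyl)propanoate
Conditions: [Rh(OH)(BINAP)]2 (2.5 mol%; BINAP = 2,2′-bis(diphenylphosphanyl)-1,1′-binaphthyl), 1,4-dioxane/H2O (10:1), 40–60 °C, argon
Reagents that add atoms: none
Why: Proposed new method: rhodium-catalysed 1,4-addition of an arylboronic acid to a 2-acyloxyacrylate with enantioselective protonation of the enolate (Hayashi–Miyaura-type addition extended to a pyruvate enol ester). Transmetalation of 7 to the hydroxo complex of monovalent rhodium should give an aryl–rhodium species that inserts the terminal CH2=C bond of 6 with the aryl group going to the unsubstituted carbon (new C3–aryl bond), and the oxa-π-allyl rhodium enolate, held in a five-membered chelate by the carbonyl oxygen of the caffeoyl ester, would be protonated at C2 by water or a guaiacol O–H inside the chiral pocket of BINAP, which returns the Rh–OH catalyst. The closest known reaction type is the same addition/enantioselective protonation sequence with 2-acetamidoacrylates, itaconates and 2-benzylacrylates, together with the acyl-oxygen chelation known from rhodium-catalysed asymmetric hydrogenation of 2-acyloxyacrylates; no ring is closed. The C2 stereocentre is controlled by the ligand alone, since 6 is achiral, so the BINAP enantiomer that delivers (R) would be fixed after the sense of protonation has been assigned in a first run. The step needs site selectivity for the 1,1-disubstituted acrylate over the cinnamoyl C=C, which the substrate secures because the latter is 1,2-disubstituted, β-aryl and deactivated by two oxygen donors, and it needs protonation to outrun β-hydride elimination to the enol ester, which the aqueous medium favours. The free phenol of 7 should be tolerated (phenols serve as proton donors in the parent reaction), and the base-free conditions spare the enol ester of 6 and the new ester of 8.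

Step 4
Reactants: 8 tert-butyl (2R)-2-{[(2E)-3-(2,2-dimethyl-1,3-benzodioxol-5-yl)prop-2-enoyl]oxy}-3-(4-hydroxy-3-methoxyphenyl)propanoate
Product: 9 clinopodic acid B, (2R)-2-{[(2E)-3-(3,4-dihydroxyphenyl)prop-2-enoyl]oxy}-3-(4-hydroxy-3-methoxyphenyl)propanoic acid
Conditions: TFA/H2O (9:1), 0 °C to rt, 2 h, N2 sweep, dark
Reagents that add atoms: none
Why: Acidolysis: the tert-butyl ester is cleaved by alkyl–oxygen fission (tert-butyl cation lost as isobutene) and the catechol acetonide is hydrolysed through its aryloxy-stabilised oxocarbenium ion, as in the release of DOPA from its acetonide in peptide chemistry, whereas the secondary caffeate ester, the (E)-alkene and the C2 stereocentre, which does not enolise in acid, should be untouched.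

**Compound list**
1 | 5-bromo-2,2-dimethyl-1,3-benzodioxole | CC1(C)Oc2ccc(Br)cc2O1 | starting material
2 | acrylic acid (prop-2-enoic acid) | C=CC(=O)O | starting material
3 | (2E)-3-(2,2-dimethyl-1,3-benzodioxol-5-yl)prop-2-enoic acid | CC1(C)Oc2ccc(/C=C/C(=O)O)cc2O1 | intermediate
4 | tert-butyl pyruvate (tert-butyl 2-oxopropanoate) | CC(=O)C(=O)OC(C)(C)C | starting material
5 | (2E)-3-(2,2-dimethyl-1,3-benzodioxol-5-yl)prop-2-enoyl chloride | CC1(C)Oc2ccc(/C=C/C(=O)Cl)cc2O1 | intermediate
6 | tert-butyl 2-{[(2E)-3-(2,2-dimethyl-1,3-benzodioxol-5-yl)prop-2-enoyl]oxy}prop-2-enoate | C=C(OC(=O)/C=C/c1ccc2OC(C)(C)Oc2c1)C(=O)OC(C)(C)C | intermediate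
7 | (4-hydroxy-3-methoxyphenyl)boronic acid | COc1cc(B(O)O)ccc1O | starting material
8 | tert-butyl (2R)-2-{[(2E)-3-(2,2-dimethyl-1,3-benzodioxol-5-yl)prop-2-enoyl]oxy}-3-(4-hydroxy-3-methoxyphenyl)propanoate | COc1cc(C[C@@H](OC(=O)/C=C/c2ccc3OC(C)(C)Oc3c2)C(=O)OC(C)(C)C)ccc1O | intermediate
9 | clinopodic acid B, (2R)-2-{[(2E)-3-(3,4-dihydroxyphenyl)prop-2-enoyl]oxy}-3-(4-hydroxy-3-methoxyphenyl)propanoic acid | COc1cc(C[C@@H](OC(=O)/C=C/c2ccc(O)c(O)c2)C(=O)O)ccc1O | target

Total step count: 4. Longest linear sequence: 4 steps (1 → 3 → 6 → 8 → 9).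

Steps most likely to fail:

Step 3. The protonation of the rhodium enolate might show poor facial control, β-hydride elimination to the enol ester might compete, or the electron-rich boronic acid might lose boron before transmetalation. The fallback uses known chemistry, sets out from 6 and comes back at 8. A ligand-free, phase-transfer Mizoroki–Heck arylation of 6 with 4-iodo-2-methoxyphenol F1 (Pd(OAc)2, n-Bu4NCl, KOAc, DMF, 60 °C), as practised with 2-acetamidoacrylates, would give tert-butyl (2Z)-2-{[(2E)-3-(2,2-dimethyl-1,3-benzodioxol-5-yl)prop-2-enoyl]oxy}-3-(4-hydroxy-3-methoxyphenyl)prop-2-enoate F2. Asymmetric hydrogenation of F2 with [Rh(cod)((R,R)-Et-DuPHOS)]BF4 (1 mol%; Et-DuPHOS = 1,2-bis(2,5-diethylphospholan-1-yl)benzene, cod = cycloocta-1,5-diene), H2 (4 bar), MeOH, rt, would then give 8. This is the established enantioselective reduction of 2-acyloxyacrylates: the enol C=C and the acyl carbonyl chelate monovalent rhodium, so the non-chelating cinnamoyl alkene should be left, and the (R,R)-ligand is expected to give (R).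

Step 2. Aldol self-condensation of the pyruvate under amine base, or polymerisation of the captodative acrylate, might outpace O-acylation by the conjugated, electron-rich acid chloride. The fallback sets out from 4 (with 1) and comes back at 6; acid 3 and step 1 would not be needed. O-Acylation of 4 with acryloyl chloride F3 (excess, Et3N, CH2Cl2, −40 °C), a small and far more electrophilic chloride, would give tert-butyl 2-(prop-2-enoyloxy)prop-2-enoate F4. A Mizoroki–Heck reaction of F4 with bromide 1 (Pd2(dba)3, P(t-Bu)3, Cy2NMe, 1,4-dioxane, rt to 40 °C; dba = dibenzylideneacetone) would then arylate the monosubstituted acrylate terminus, which inserts faster than the 1,1-disubstituted one, and give 6.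

Step 4. The tert-butyl cation might alkylate the catechol and guaiacol rings, and the depside ester might slowly hydrolyse while the acetonide is being cleaved. The fallback carries the carboxyl group as an allyl ester, so that no carbocation is formed at the end; it sets out from chloride 5 and comes back at 9. Allyl pyruvate F5 (from pyruvic acid and allyl alcohol, TsOH, toluene, removal of water) would be O-acylated with 5 as in step 2 to give prop-2-en-1-yl 2-{[(2E)-3-(2,2-dimethyl-1,3-benzodioxol-5-yl)prop-2-enoyl]oxy}prop-2-enoate F6. Arylation with 7 as in step 3 would give prop-2-en-1-yl (2R)-2-{[(2E)-3-(2,2-dimethyl-1,3-benzodioxol-5-yl)prop-2-enoyl]oxy}-3-(4-hydroxy-3-methoxyphenyl)propanoate F7. Pd(PPh3)4 (2 mol%, zerovalent palladium) and morpholine in THF would remove the allyl group through the π-allyl complex under neutral conditions and give (2R)-2-{[(2E)-3-(2,2-dimethyl-1,3-benzodioxol-5-yl)prop-2-enoyl]oxy}-3-(4-hydroxy-3-methoxyphenyl)propanoic acid F8. Aqueous TFA (9:1, 0 °C to rt) would then hydrolyse the acetonide alone and give 9.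

Further compounds
F1 | step 3 | 4-iodo-2-methoxyphenol | COc1cc(I)ccc1O
F2 | step 3 | tert-butyl (2Z)-2-{[(2E)-3-(2,2-dimethyl-1,3-benzodioxol-5-yl)prop-2-enoyl]oxy}-3-(4-hydroxy-3-methoxyphenyl)prop-2-enoate | COc1cc(/C=C(\OC(=O)/C=C/c2ccc3OC(C)(C)Oc3c2)C(=O)OC(C)(C)C)ccc1O
F3 | step 2 | acryloyl chloride (prop-2-enoyl chloride) | C=CC(=O)Cl
F4 | step 2 | tert-butyl 2-(prop-2-enoyloxy)prop-2-enoate | C=CC(=O)OC(=C)C(=O)OC(C)(C)C
F5 | step 4 | allyl pyruvate (prop-2-en-1-yl 2-oxopropanoate) | CC(=O)C(=O)OCC=C
F6 | step 4 | prop-2-en-1-yl 2-{[(2E)-3-(2,2-dimethyl-1,3-benzodioxol-5-yl)prop-2-enoyl]oxy}prop-2-enoate | C=C(OC(=O)/C=C/c1ccc2OC(C)(C)Oc2c1)C(=O)OCC=C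
F7 | step 4 | prop-2-en-1-yl (2R)-2-{[(2E)-3-(2,2-dimethyl-1,3-benzodioxol-5-yl)prop-2-enoyl]oxy}-3-(4-hydroxy-3-methoxyphenyl)propanoate | COc1cc(C[C@@H](OC(=O)/C=C/c2ccc3OC(C)(C)Oc3c2)C(=O)OCC=C)ccc1O
F8 | step 4 | (2R)-2-{[(2E)-3-(2,2-dimethyl-1,3-benzodioxol-5-yl)prop-2-enoyl]oxy}-3-(4-hydroxy-3-methoxyphenyl)propanoic acid | COc1cc(C[C@@H](OC(=O)/C=C/c2ccc3OC(C)(C)Oc3c2)C(=O)O)ccc1O
A1 | direct plan | tert-butyl (2R)-3-[4-(tert-butyldimethylsilyloxy)-3-methoxyphenyl]-2-hydroxypropanoate | COc1cc(C[C@@H](O)C(=O)OC(C)(C)C)ccc1O[Si](C)(C)C(C)(C)C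
A2 | direct plan | (2E)-3-[3,4-bis(tert-butyldimethylsilyloxy)phenyl]prop-2-enoic acid | OC(=O)/C=C/c1ccc(O[Si](C)(C)C(C)(C)C)c(O[Si](C)(C)C(C)(C)C)c1
A3 | direct plan | tert-butyl (2R)-2-{[(2E)-3-[3,4-bis(tert-butyldimethylsilyloxy)phenyl]prop-2-enoyl]oxy}-3-[4-(tert-butyldimethylsilyloxy)-3-methoxyphenyl]propanoate | COc1cc(C[C@@H](OC(=O)/C=C/c2ccc(O[Si](C)(C)C(C)(C)C)c(O[Si](C)(C)C(C)(C)C)c2)C(=O)OC(C)(C)C)ccc1O[Si](C)(C)C(C)(C)C
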